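The readings were generated by integration on assumed constants.

Time was what I had to plan by: 2.5 min of stirring at 0.24 M of starting complex, and the decision was whether the next run needed 1.80 equiv of scavenger or whether 1.20 equiv would do.

common to all: starting complex 0.24 M
- beta: incoming ligand 2.5 equiv; scavenger 0.95 equiv; run made earlier
- delta: incoming ligand 2.5 equiv; scavenger 1.4 equiv; run made earlier
- theta: incoming ligand 2.5 equiv; scavenger 1.7 equiv; run made earlier
- south-west: incoming ligand 2.50 equiv; scavenger 1.20 equiv; time 2.5 min
- north-east: incoming ligand 2.50 equiv; scavenger 1.80 equiv; time 2.5 min

- beta (time / s: starting complex / %, complex with two exchanged / %): 15.0: 89.5, 0.2; 30.0: 79.9, 0.8; 50.0: 70.6, 2.1; 60.0: 65.3, 3.1; 80.0: 57.2, 4.4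
- delta (time / s: starting complex / %, complex with two exchanged / %): 15.0: 89.3, 0.9; 30.0: 80.3, 1.6; 50.0: 70.1, 2.3; 60.0: 64.7, 3.4; 80.0: 57.2, 4.2
- theta (time / s: starting complex / %, complex with two exchanged / %): 10.0: 92.6, 0; 20.0: 85.5, 0.3; 40.0: 74.5, 1.1; 50.0: 69.4, 2.1; 80.0: 57.0, 5.2

(standard deviation of a reading: 0.5 percentage points)



1. part of the starting complex that has reacted at the end, south-west
2. part of the starting complex that has reacted at the end, north-east
3. what raising the equivalents of scavenger from its lowest to its highest value here does to the part of the starting complex that has reacted (changes below 5 percentage points count as none) (it falls / no change / it rises)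

At 80.0 s the starting complex read 57.2%, 57.2% and 57.0% with scavenger at 0.95 equiv, 1.4 equiv and 1.7 equiv, against a scatter of 0.5 percentage points, so I left scavenger out of my rate. A pseudo-first-order line holds the incoming ligand at its charge of 0.600 M, which it cannot keep. I therefore counted one incoming ligand lost per starting complex lost and integrated the rate, first order in each, in closed form. The logarithm of the share of incoming ligand left over the share of starting complex left, divided by the difference of the two charges in molar and by the time, is what I called the first-exchange constant: 0.0129 M⁻¹ s⁻¹, read from the last beta reading.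

Carried to 2.5 min, it takes that ratio of shares to 2.00, so I expected 62.6% reacted in south-west and in north-east alike, and I would have charged the smaller amount. The forecast gave 62.5% (58.5% to 66.5%) for south-west and 63% (59.5% to 66.5%) for north-east, with no change, holding that “scavenger shouldn't run out in either run”.

The flasks gave 62.1% in south-west and 62.1% in north-east: no change.

    starting complex + incoming ligand ⇌ leaving ligand + complex with one exchanged (K = 2.80, k = 0.0130 M⁻¹ s⁻¹)
    complex with one exchanged + incoming ligand ⇌ leaving ligand + complex with two exchanged (K = 0.730, k = 0.00520 M⁻¹ s⁻¹)
    leaving ligand + starting complex ⇌ idle adduct, settled at all times (K = 1.10 M⁻¹)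
    scavenger + leaving ligand → scavenged by-product (k = 9.20 M⁻¹ s⁻¹)

The north-east answer has moved by 5 points with incoming ligand at 2.19 equiv or 2.85 equiv, the other amounts and the time held, or with starting complex at 0.205 M or 0.282 M, the equivalents and the time held, and a move of that size from 62.1% lies outside the forecast's range of 59.5% to 66.5%. At 1.25 min in north-east, the first-exchange constant leaves 59.1% of the starting complex, and the flask held 59.0%.

For a neighbour of north-east charged with 0.41 M, same equivalents and time, the constant gives 79.2% reacted; the computed flask gives 77.8%.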